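The pitfall with a loading this low was to warm the flask to help the catalyst along, before counting what warmth does to the fate of X.

    X + L → L + Q (k1 = 3050 M⁻¹ min⁻¹, Ea1 = 50.0 kJ mol⁻¹)
    X → E (k2 = 0.0108 min⁻¹, Ea2 = 99.0 kJ mol⁻¹)
    2 L ⇌ L2, settled at all times (K3 = 5160 M⁻¹, ΔH3 = −31.0 kJ mol⁻¹)
    (constants at 20 °C)

| flask | X | L | temperature | time |
|---|---|---|---|---|
| north-east | 22 mM | 0.36 mol% | 20 °C | 80 min |
| west | 22 mM | 0.36 mol% | 50 °C | 80 min |
| south-east | 22 mM | 0.36 mol% | 80 °C | 80 min |

- a doubled species enters its step squared and goes two at a time
- all constants are for 20 °C and move with temperature by the activation energies and enthalpies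

- the flask with the highest amount of Q, in percent of the X charged ("all alike" if they lie within 1.5 percentage points) (north-east / west / south-east / all alike)
- final Q, as a percentage of the X charged, in north-east
- final Q, as a percentage of the X charged, in west
- final Q, as a percentage of the X charged, in south-east

X was my limiting reagent, so I kept a ledger of X. First entry: the charge stood at 278 X for each L charged. That looked heavy, but L comes back from each round, so X falls in a pseudo-first-order way at constant [L].

Second entry: the catalyst charged was 0.0792 mM, and part of it sits as L2. I solved [L] + 2[L2] = 0.0792 mM, with [L2] equal to 5160 M⁻¹ times [L] squared. In north-east this left [L] = 0.0517 mM.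

Third entry: X leaves by two doors, at k1[L] towards Q and at k2 towards E. In north-east, k1[L]/k2 came to 14.6. I called this the split, the X that become Q for each X that becomes E; it is a selectivity factor. [X] cancels from it.

To close the books, X in north-east had a lifetime of 5.94 min, far shorter than the 80 min allowed. So I shared the whole charge by the split: 93.6% to Q and 6.41% to E.

For south-east, the balance constant shrank to 595 M⁻¹, so [L] rose to 0.0729 mM. Yet the split there fell to 0.676. X in south-east had a lifetime of 0.0556 min, far shorter than the 80 min allowed, so the split books 40.3% to Q. I did not work west by hand.

The forecast named north-east, with 93.6% (92.5% to 94.5%) in north-east, 74.1% (72% to 76%) in west and 40.3% (38% to 43%) in south-east. Its grounds: “Heating frees a little more L, but the much higher activation energy of the X → E step outweighs this”.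

The simulation gave Q of 93.6% in north-east, 74.1% in west and 40.3% in south-east, so north-east stood highest and the forecast held. In north-east at 4.12 min, X had a half-life of 4.4 min by the step to Q and 64 min by the step to E, and the rates of the two steps stood at a ratio of 15. From the coldest flask to the hottest, the constant of the step to Q grew by a factor of 33 and that of the step to E by 990, and Q fell from 93.6% to 40.3%.

Take the neighbour, a north-east flask left until 3.0 h. The split of 14.6 has no time in it, so it gives 93.6% again. The computed flask held 93.6% of Q and 6.41% of E.

Its constants are assumed; no experiment stands behind them.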